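**Retrosynthetic overview**

- Ring C is cut at O1–C2 and C4–C4a together. The target goes back to a mono-ferulate ester of 2-(1,1-dimethylallyl)phloroglucinol: light moves the acyl group from oxygen to the ortho carbon (photo-Fries), and chalcone isomerase in the same vessel closes the pyranone and sets C2.
- Enabling feature: ring A is a phloroglucinol in which every carbon open to the acyl shift is a C–H lying between two hydroxyls. The shift can therefore give only one 2',4',6'-trihydroxychalcone, and its free ortho-hydroxyl/enone array (O1···C2=C3–C4=O) is the native substrate pattern of the enzyme.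
- The ester is cut at the acyl–O bond into the free triol and O-silylated ferulic acid (Steglich esterification, then desilylation).
- The triol is cut at the aryl–C(CH3)2 bond: aromatic Claisen rearrangement of the prenyl ether of bis-MOM phloroglucinol builds the quaternary carbon.
- Ring order: rings A and B are bought as phloroglucinol and ferulic acid; ring C is the only ring made, in the last step.

Key step: step 8

Remark: the target is read as the 2S enantiomer, the configuration plant chalcone isomerases deliver; the enzyme is assumed to accept the ring-A tert-alkyl chalcone as it accepts other 2',4',6'-trihydroxychalcones.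

**Route**

Step 1
Reactants: 1 phloroglucinol (benzene-1,3,5-triol)
Product: 2 3,5-bis(methoxymethoxy)phenol
Conditions: MOMCl (2.1 equiv), K2CO3, acetone, 0 °C to rt
Reagents that add atoms: chloromethyl methyl ether (MOMCl), COCCl
Why: Williamson-type O-alkylation of the phenoxides by the oxocarbenium-like chloride; the triol is threefold symmetric, so any bis-ether is the same compound, and the mono- and tris-ethers formed beside it are removed by chromatography; no stereocentre is formed.

Step 2
Reactants: 2 3,5-bis(methoxymethoxy)phenol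
Product: 3 1,3-bis(methoxymethoxy)-5-[(3-methylbut-2-en-1-yl)oxy]benzene
Conditions: prenyl bromide, K2CO3, acetone, 50 °C
Reagents that add atoms: prenyl bromide (1-bromo-3-methylbut-2-ene), CC(C)=CCBr
Why: Williamson ether synthesis in which the single phenoxide displaces the primary allylic bromide (SN2), O-alkylation being favoured with K2CO3 in acetone; no stereocentre is formed.

Step 3
Reactants: 3 1,3-bis(methoxymethoxy)-5-[(3-methylbut-2-en-1-yl)oxy]benzene
Product: 5 3,5-bis(methoxymethoxy)-2-(2-methylbut-3-en-2-yl)phenol, via ortho-dienone 4 (not isolated)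
Conditions: PhNEt2, 190 °C, Ar, sealed vessel
Reagents that add atoms: none
Why: Aromatic Claisen rearrangement: the [3,3] shift joins the dimethyl-substituted allyl terminus to one of the two equivalent ortho carbons to give dienone 4, which the amine solvent helps enolise to phenol 5 before a Cope shift to the para carbon or the abnormal Claisen pathway can intervene; the new quaternary carbon is not a stereocentre.

Step 4
Reactants: 5 3,5-bis(methoxymethoxy)-2-(2-methylbut-3-en-2-yl)phenol
Product: 6 2-(2-methylbut-3-en-2-yl)benzene-1,3,5-triol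
Conditions: 2 M aq. HCl, THF, 45 °C, Ar
Reagents that add atoms: none
Why: Acid-catalysed hydrolysis of the two aryl methoxymethyl acetals; the monosubstituted alkene is not protonated under these mild conditions, so oxa-cyclisation to a dihydrobenzofuran should not compete, and argon protects the electron-rich triol; no stereocentre is formed.

Step 5
Reactants: 7 ferulic acid ((2E)-3-(4-hydroxy-3-methoxyphenyl)prop-2-enoic acid)
Product: 9 (2E)-3-{4-[(tert-butyldimethylsilyl)oxy]-3-methoxyphenyl}prop-2-enoic acid, via bis-silyl ester 8 (not isolated)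
Conditions: TBSCl (2.3 equiv), imidazole, DMF, rt; then AcOH/THF/H2O, rt
Reagents that add atoms: tert-butyldimethylsilyl chloride (TBSCl), CC(C)(C)[Si](C)(C)Cl
Why: Silylation of both the phenol and the acid, followed by selective hydrolysis of the far more labile silyl ester of 8, which leaves the aryl silyl ether; the E alkene is untouched.

Step 6
Reactants: 6 2-(2-methylbut-3-en-2-yl)benzene-1,3,5-triol, 9 (2E)-3-{4-[(tert-butyldimethylsilyl)oxy]-3-methoxyphenyl}prop-2-enoic acid
Product: 10 3,5-dihydroxy-4-(2-methylbut-3-en-2-yl)phenyl (2E)-3-{4-[(tert-butyldimethylsilyl)oxy]-3-methoxyphenyl}prop-2-enoate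
Conditions: DIC (1.0 equiv), DMAP (0.1 equiv), THF, −20 °C to rt, Ar, 6 in slight excess
Reagents that add atoms: none
Why: Steglich esterification in which the DMAP-derived acylpyridinium acylates the one hydroxyl not flanked by the quaternary carbon, low temperature and excess triol holding the reaction at the mono-ester; a minor ester on a hindered hydroxyl would do no harm because it leads to the same chalcone in step 8.

Step 7
Reactants: 10 3,5-dihydroxy-4-(2-methylbut-3-en-2-yl)phenyl (2E)-3-{4-[(tert-butyldimethylsilyl)oxy]-3-methoxyphenyl}prop-2-enoate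
Product: 11 3,5-dihydroxy-4-(2-methylbut-3-en-2-yl)phenyl (2E)-3-(4-hydroxy-3-methoxyphenyl)prop-2-enoate
Conditions: TBAF (1.1 equiv), AcOH (1.2 equiv), THF, 0 °C
Reagents that add atoms: none
Why: Fluoride-induced cleavage of the aryl silyl ether, driven by the Si–F bond; acetic acid buffers the phenoxide so that the aryl ester is neither cleaved nor transferred.

Step 8
Reactants: 11 3,5-dihydroxy-4-(2-methylbut-3-en-2-yl)phenyl (2E)-3-(4-hydroxy-3-methoxyphenyl)prop-2-enoate
Product: 14 (2S)-5,7-dihydroxy-2-(4-hydroxy-3-methoxyphenyl)-6-(2-methylbut-3-en-2-yl)-2,3-dihydro-4H-chromen-4-one, via acyl-dienone 12 (not isolated), via chalcone 13 (not isolated)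
Conditions: hν (325 nm LEDs, flow photoreactor), chalcone isomerase (EC 5.5.1.6, recombinant plant enzyme), KH2PO4/K2HPO4 buffer (pH 6.2), 1% Brij 35, 5% DMSO, Ar, 10 °C
Reagents that add atoms: none
Why: Proposed new method: light absorbed by the ferulate ester of 11 (the protein is transparent at this wavelength) homolyses the aryl O–C(=O) bond and the micelle-caged phenoxyl/acyl radical pair recombines at one of the two equivalent ortho C–H carbons, the para carbon being blocked by the quaternary substituent, to give dienone 12, which enolises to chalcone 13; this is the photo-Fries rearrangement, known for aryl cinnamates that give 2'-hydroxychalcones, and because the acyl carbon is delivered within a radical pair the competing conjugate C-alkylation to a 4-aryldihydrocoumarin cannot occur. Chalcone isomerase in the same solution then takes up 13 as it forms and adds the ortho phenoxide oxygen to the β-carbon of the enone, closing ring C in a 6-endo-trig oxa-Michael addition, the known reaction of this enzyme class with 2',4',6'-trihydroxychalcones; what is new is running the two events concurrently in one aqueous vessel and on a chalcone with a tert-alkyl group on ring A. The only stereocentre, C2, is set by the enzyme active site, which lets the phenoxide reach one enantioface of the enone only and should deliver the 2S configuration. pH 6.2 and 10 °C keep the uncatalysed non-selective closure and the ring-opening racemisation of the 5-hydroxyflavanone slow, and any flavanone reopened by light is returned to the same 2S product by the enzyme, which also removes the strongly absorbing chalcone before it can act as an inner filter. The step needs C-acylation at a carbon between two hydroxyls, secured because every position open to the acyl shift is of that kind, and closure through the unhindered ortho oxygen and not the one next to the 1,1-dimethylallyl group, secured because that hindered hydroxyl is buttressed by the quaternary carbon into the hydrogen bond to C=O (it becomes the chelated 5-OH) while the other ortho oxygen stays free to ionise and attack.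

**Compound list**

1 | phloroglucinol (benzene-1,3,5-triol) | Oc1cc(O)cc(O)c1 | starting material
2 | 3,5-bis(methoxymethoxy)phenol | COCOc1cc(O)cc(OCOC)c1 | intermediate
3 | 1,3-bis(methoxymethoxy)-5-[(3-methylbut-2-en-1-yl)oxy]benzene | COCOc1cc(OCC=C(C)C)cc(OCOC)c1 | intermediate
4 | 3,5-bis(methoxymethoxy)-6-(2-methylbut-3-en-2-yl)cyclohexa-2,4-dien-1-one (ortho-dienone, racemic, not isolated) | C=CC(C)(C)C1C(=O)C=C(OCOC)C=C1OCOC | intermediate
5 | 3,5-bis(methoxymethoxy)-2-(2-methylbut-3-en-2-yl)phenol | C=CC(C)(C)c1c(O)cc(OCOC)cc1OCOC | intermediate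
6 | 2-(2-methylbut-3-en-2-yl)benzene-1,3,5-triol | C=CC(C)(C)c1c(O)cc(O)cc1O | intermediate
7 | ferulic acid, (2E)-3-(4-hydroxy-3-methoxyphenyl)prop-2-enoic acid | COc1cc(/C=C/C(=O)O)ccc1O | starting material
8 | tert-butyldimethylsilyl (2E)-3-{4-[(tert-butyldimethylsilyl)oxy]-3-methoxyphenyl}prop-2-enoate (bis-silyl ester, not isolated) | COc1cc(/C=C/C(=O)O[Si](C)(C)C(C)(C)C)ccc1O[Si](C)(C)C(C)(C)C | intermediate
9 | (2E)-3-{4-[(tert-butyldimethylsilyl)oxy]-3-methoxyphenyl}prop-2-enoic acid | COc1cc(/C=C/C(=O)O)ccc1O[Si](C)(C)C(C)(C)C | intermediate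
10 | 3,5-dihydroxy-4-(2-methylbut-3-en-2-yl)phenyl (2E)-3-{4-[(tert-butyldimethylsilyl)oxy]-3-methoxyphenyl}prop-2-enoate | C=CC(C)(C)c1c(O)cc(OC(=O)/C=C/c2ccc(O[Si](C)(C)C(C)(C)C)c(OC)c2)cc1O | intermediate
11 | 3,5-dihydroxy-4-(2-methylbut-3-en-2-yl)phenyl (2E)-3-(4-hydroxy-3-methoxyphenyl)prop-2-enoate | C=CC(C)(C)c1c(O)cc(OC(=O)/C=C/c2ccc(O)c(OC)c2)cc1O | intermediate
12 | 3,5-dihydroxy-2-[(2E)-3-(4-hydroxy-3-methoxyphenyl)prop-2-enoyl]-4-(2-methylbut-3-en-2-yl)cyclohexa-3,5-dien-1-one (acyl-dienone, racemic, not isolated) | C=CC(C)(C)C1=C(O)C(C(=O)/C=C/c2ccc(O)c(OC)c2)C(=O)C=C1O | intermediate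
13 | (2E)-3-(4-hydroxy-3-methoxyphenyl)-1-[2,4,6-trihydroxy-3-(2-methylbut-3-en-2-yl)phenyl]prop-2-en-1-one (chalcone, not isolated) | C=CC(C)(C)c1c(O)cc(O)c(C(=O)/C=C/c2ccc(O)c(OC)c2)c1O | intermediate
14 | (2S)-5,7-dihydroxy-2-(4-hydroxy-3-methoxyphenyl)-6-(2-methylbut-3-en-2-yl)-2,3-dihydro-4H-chromen-4-one | C=CC(C)(C)c1c(O)cc2c(c1O)C(=O)C[C@@H](c1ccc(O)c(OC)c1)O2 | target

**Step count**

Total step count: 8. Longest linear sequence: 7 steps from phloroglucinol (steps 1, 2, 3, 4, 6, 7, 8); step 5 is the ferulic acid branch.

**Steps most likely to fail**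

Step 8 (proposed new method). Several processes could go wrong:
- the excited ferulate may relax mainly by E/Z isomerisation instead of O–acyl homolysis, so the acyl shift is slow;
- the enzyme may lose activity under irradiation or fail to outpace the uncatalysed, non-selective ring closure;
- ring closure through the hindered hydroxyl would give the regioisomer with the allyl group next to O1.

The fallback uses known chemistry, sets out from triol 6 and returns at chalcone 13, then target 14. Triol 6 is C-acetylated under Friedel–Crafts conditions (Ac2O, BF3·OEt2, 0 °C to rt) to the acetophenone 1-[2,4,6-trihydroxy-3-(2-methylbut-3-en-2-yl)phenyl]ethan-1-one F1. Its two more accessible hydroxyls are protected (MOMCl, iPr2NEt, CH2Cl2) to give 1-[2-hydroxy-4,6-bis(methoxymethoxy)-3-(2-methylbut-3-en-2-yl)phenyl]ethan-1-one F2. Claisen–Schmidt condensation with commercial 3-methoxy-4-(methoxymethoxy)benzaldehyde (KOH, EtOH/H2O, rt) gives the protected chalcone (2E)-1-[2-hydroxy-4,6-bis(methoxymethoxy)-3-(2-methylbut-3-en-2-yl)phenyl]-3-[3-methoxy-4-(methoxymethoxy)phenyl]prop-2-en-1-one F3. Mild aqueous HCl in THF removes the three acetals to give chalcone 13, now isolated, which is cyclised in a separate dark operation with chalcone isomerase at pH 6.2 to 14. This builds the aryl ketone without light and keeps the enzyme away from the photochemistry.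

Step 3. The ortho-dienone may undergo a Cope shift to the para carbon, and the first-formed ortho-allyl phenol may enter the abnormal Claisen pathway or cyclise onto its own alkene at the reaction temperature. The fallback sets out from ether 3 and returns at phenol 5. The rearrangement is run as a rearrangement–acylation cascade (Ac2O, NaOAc, PhNEt2, 180 °C) so that the phenol never exists free but is captured as 3,5-bis(methoxymethoxy)-2-(2-methylbut-3-en-2-yl)phenyl acetate F4. Methanolysis (K2CO3, MeOH, rt) then gives 5.

Step 6. Acylation may run on to bis-esters, the activated acid may rearrange to an N-acylurea, and the electron-rich triol may oxidise while it is handled. The fallback sets out from phenol 5 and returns at chalcone 13 inside step 8: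
- The single free hydroxyl of 5 is esterified with acid 9 (DIC, DMAP, CH2Cl2, rt), so exactly one ester can form: 3,5-bis(methoxymethoxy)-2-(2-methylbut-3-en-2-yl)phenyl (2E)-3-{4-[(tert-butyldimethylsilyl)oxy]-3-methoxyphenyl}prop-2-enoate F5.
- Aqueous HCl in THF removes the two acetals to give 3,5-dihydroxy-2-(2-methylbut-3-en-2-yl)phenyl (2E)-3-{4-[(tert-butyldimethylsilyl)oxy]-3-methoxyphenyl}prop-2-enoate F6.
- Buffered fluoride (TBAF, AcOH) gives 3,5-dihydroxy-2-(2-methylbut-3-en-2-yl)phenyl (2E)-3-(4-hydroxy-3-methoxyphenyl)prop-2-enoate F7.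
- Under the conditions of step 8 the acyl group of F7 shifts to its only free ortho carbon through 3,5-dihydroxy-6-[(2E)-3-(4-hydroxy-3-methoxyphenyl)prop-2-enoyl]-2-(2-methylbut-3-en-2-yl)cyclohexa-2,4-dien-1-one F8, which enolises to the same chalcone 13 and is closed by the enzyme to 14.

Further compounds
F1 | step 8 | 1-[2,4,6-trihydroxy-3-(2-methylbut-3-en-2-yl)phenyl]ethan-1-one | C=CC(C)(C)c1c(O)cc(O)c(C(C)=O)c1O
F2 | step 8 | 1-[2-hydroxy-4,6-bis(methoxymethoxy)-3-(2-methylbut-3-en-2-yl)phenyl]ethan-1-one | C=CC(C)(C)c1c(OCOC)cc(OCOC)c(C(C)=O)c1O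
F3 | step 8 | (2E)-1-[2-hydroxy-4,6-bis(methoxymethoxy)-3-(2-methylbut-3-en-2-yl)phenyl]-3-[3-methoxy-4-(methoxymethoxy)phenyl]prop-2-en-1-one | C=CC(C)(C)c1c(OCOC)cc(OCOC)c(C(=O)/C=C/c2ccc(OCOC)c(OC)c2)c1O
F4 | step 3 | 3,5-bis(methoxymethoxy)-2-(2-methylbut-3-en-2-yl)phenyl acetate | C=CC(C)(C)c1c(OC(C)=O)cc(OCOC)cc1OCOC
F5 | step 6 | 3,5-bis(methoxymethoxy)-2-(2-methylbut-3-en-2-yl)phenyl (2E)-3-{4-[(tert-butyldimethylsilyl)oxy]-3-methoxyphenyl}prop-2-enoate | C=CC(C)(C)c1c(OC(=O)/C=C/c2ccc(O[Si](C)(C)C(C)(C)C)c(OC)c2)cc(OCOC)cc1OCOC
F6 | step 6 | 3,5-dihydroxy-2-(2-methylbut-3-en-2-yl)phenyl (2E)-3-{4-[(tert-butyldimethylsilyl)oxy]-3-methoxyphenyl}prop-2-enoate | C=CC(C)(C)c1c(OC(=O)/C=C/c2ccc(O[Si](C)(C)C(C)(C)C)c(OC)c2)cc(O)cc1O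
F7 | step 6 | 3,5-dihydroxy-2-(2-methylbut-3-en-2-yl)phenyl (2E)-3-(4-hydroxy-3-methoxyphenyl)prop-2-enoate | C=CC(C)(C)c1c(OC(=O)/C=C/c2ccc(O)c(OC)c2)cc(O)cc1O
F8 | step 6 | 3,5-dihydroxy-6-[(2E)-3-(4-hydroxy-3-methoxyphenyl)prop-2-enoyl]-2-(2-methylbut-3-en-2-yl)cyclohexa-2,4-dien-1-one | C=CC(C)(C)C1=C(O)C=C(O)C(C(=O)/C=C/c2ccc(O)c(OC)c2)C1=O
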